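**Retrosynthetic overview**
- Target ⇒ acyclic epoxy aldehyde carrying a tetrasubstituted (Z)-β-iodo enoate: intramolecular Ni/Cr vinylation of the C6 aldehyde by the C7 iodide, the alkoxide lactonising onto the cis ester (C6–C7 and O–C12 bonds), so the ten-membered carbocycle and the butenolide form together.
- Epoxy aldehyde ⇒ E-allylic alcohol (Sharpless epoxidation sets C4/C5) ⇒ enal from a vinylogous Mukaiyama aldol (C2–C3 bond, C2 stereocentre) between a Z-enal and the silyl dienol ether of prenal.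
- Tetrasubstituted iodo enoate ⇒ γ-acyloxy ynoate + iodide + formaldehyde (iodo-aldol, brings C13); C8 stereocentre ⇒ asymmetric addition of methyl propiolate to a β,γ-unsaturated aldehyde.
- That aldehyde ⇒ (Z)-3-methylpent-2-en-4-yn-1-ol, which supplies C2, C1, C10, C14, C9, C8 and the Z olefin.
- Ring order: oxirane first (step 12), then carbocycle and butenolide in one operation (step 14).

Assumption: locants C1–C15 in the comments follow germacrane numbering of the target (lactone oxygen on C6, methacrylate on C8, acetates on C2 and C13); the enynol (a bulk vitamin A intermediate), methyl propiolate, paraformaldehyde and prenal are bought.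

**Route**

Step 1
Reactants: 1 (Z)-3-methylpent-2-en-4-yn-1-ol
Product: 2 (Z)-tert-butyl[(3-methylpent-2-en-4-yn-1-yl)oxy]diphenylsilane
Conditions: TBDPSCl, imidazole, DMF, 0 °C to rt
Reagents that add atoms: tert-butyl(chloro)diphenylsilane, CC(C)(C)[Si](Cl)(c1ccccc1)c1ccccc1
Why: Standard silylation of the primary allylic alcohol masks the future C2 oxygen with a group that survives the borane, organozinc and Lewis-acid steps, and the Z olefin bought with the starting material is untouched.

Step 2
Reactants: 2 (Z)-tert-butyl[(3-methylpent-2-en-4-yn-1-yl)oxy]diphenylsilane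
Product: 4 (Z)-5-[(tert-butyldiphenylsilyl)oxy]-3-methylpent-3-enal, via dienylborane 3 (not isolated)
Conditions: Cy2BH, THF, 0 °C; then H2O2, pH 7 phosphate buffer, 0 °C
Reagents that add atoms: dicyclohexylborane, B(C1CCCCC1)C1CCCCC1; hydrogen peroxide, OO
Why: Anti-Markovnikov hydroboration–oxidation of the terminal alkyne, in which the hindered dialkylborane adds once with boron on the terminal carbon and ignores the trisubstituted olefin, and buffered oxidation releases a dienol whose kinetic α-protonation gives the β,γ-unsaturated aldehyde (C8) with the Z olefin intact.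

Step 3
Reactants: 4 (Z)-5-[(tert-butyldiphenylsilyl)oxy]-3-methylpent-3-enal; 5 methyl propiolate
Product: 6 methyl (4S,6Z)-8-[(tert-butyldiphenylsilyl)oxy]-4-hydroxy-6-methyloct-6-en-2-ynoate
Conditions: (R,R)-ProPhenol (20 mol %), Me2Zn, Ph3PO (40 mol %), toluene, 0 °C
Reagents that add atoms: none
Why: Trost ProPhenol–zinc alkynylation, in which the dinuclear zinc complex delivers the zinc propiolate to one face of the aldehyde under conditions mild enough for this enolisable substrate and sets C8 as S (the ligand antipode is used if the sense on this aldehyde proves opposite).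

Step 4
Reactants: 6 methyl (4S,6Z)-8-[(tert-butyldiphenylsilyl)oxy]-4-hydroxy-6-methyloct-6-en-2-ynoate
Product: 7 methyl (4S,6Z)-8-[(tert-butyldiphenylsilyl)oxy]-4-(methacryloyloxy)-6-methyloct-6-en-2-ynoate
Conditions: methacrylic anhydride, pyridine, DMAP (cat.), CH2Cl2, 0 °C
Reagents that add atoms: methacrylic anhydride, C=C(C)C(=O)OC(=O)C(C)=C
Why: DMAP-catalysed acylation installs the C8 methacrylate of the target with retention at C8, so this oxygen needs no separate protecting group.

Step 5
Reactants: 7 methyl (4S,6Z)-8-[(tert-butyldiphenylsilyl)oxy]-4-(methacryloyloxy)-6-methyloct-6-en-2-ynoate; 8 formaldehyde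
Product: 10 methyl (2Z,4S,6Z)-2-(acetoxymethyl)-8-[(tert-butyldiphenylsilyl)oxy]-3-iodo-4-(methacryloyloxy)-6-methylocta-2,6-dienoate, via hydroxymethyl iodoenoate 9 (not isolated)
Conditions: MgI2, CH2O (gas, from cracked paraformaldehyde), CH2Cl2, 0 °C to rt; then Ac2O, pyridine, DMAP, 0 °C
Reagents that add atoms: magnesium iodide, [Mg+2].[I-].[I-]; acetic anhydride, CC(=O)OC(C)=O
Why: Iodo-aldol (β-iodo Morita–Baylis–Hillman-type) three-component reaction, in which iodide adds to C7 of the magnesium-activated ynoate and the allenolate takes up formaldehyde at C11 on the side away from iodine (the same anti course that makes hydroiodination of 2-alkynoates Z-selective), leaving iodine cis to the ester and C13 cis to C8, after which the alkoxide is acetylated in the same flask.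

Step 6
Reactants: 10 methyl (2Z,4S,6Z)-2-(acetoxymethyl)-8-[(tert-butyldiphenylsilyl)oxy]-3-iodo-4-(methacryloyloxy)-6-methylocta-2,6-dienoate
Product: 11 methyl (2Z,4S,6Z)-2-(acetoxymethyl)-8-hydroxy-3-iodo-4-(methacryloyloxy)-6-methylocta-2,6-dienoate
Conditions: HF·pyridine, THF–pyridine, 0 °C to rt
Reagents that add atoms: none
Why: Fluoride-driven desilylation under buffered, non-basic conditions frees the primary allylic alcohol without ester migration or attack on the β-iodo enoate.

Step 7
Reactants: 11 methyl (2Z,4S,6Z)-2-(acetoxymethyl)-8-hydroxy-3-iodo-4-(methacryloyloxy)-6-methylocta-2,6-dienoate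
Product: 12 methyl (2Z,4S,6Z)-2-(acetoxymethyl)-3-iodo-4-(methacryloyloxy)-6-methyl-8-oxoocta-2,6-dienoate
Conditions: MnO2, CH2Cl2, rt
Reagents that add atoms: none
Why: Chemoselective MnO2 oxidation of the only free allylic alcohol gives the Z enal (C2) under neutral conditions that do not isomerise the olefin.

Step 8
Reactants: 13 3-methylbut-2-enal (prenal)
Product: 14 (E)-tert-butyldimethyl[(3-methylbuta-1,3-dien-1-yl)oxy]silane
Conditions: TBSOTf, Et3N, Et2O, 0 °C to rt
Reagents that add atoms: tert-butyldimethylsilyl trifluoromethanesulfonate, CC(C)(C)[Si](C)(C)OS(=O)(=O)C(F)(F)F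
Why: Soft enolisation (O-silylation with γ-deprotonation) gives the conjugated silyl dienol ether, the γ-nucleophilic C3–C6 unit that carries C15.

Step 9
Reactants: 12 methyl (2Z,4S,6Z)-2-(acetoxymethyl)-3-iodo-4-(methacryloyloxy)-6-methyl-8-oxoocta-2,6-dienoate; 14 (E)-tert-butyldimethyl[(3-methylbuta-1,3-dien-1-yl)oxy]silane
Product: 15 methyl (2Z,4S,6Z,8S,10E)-2-(acetoxymethyl)-8-hydroxy-3-iodo-4-(methacryloyloxy)-6,10-dimethyl-12-oxododeca-2,6,10-trienoate
Conditions: (R)-4-(indol-3-ylmethyl)-2-phenyl-3-tosyl-1,3,2-oxazaborolidin-5-one (from N-Ts-D-tryptophan, 50 mol %), iPrOH, EtCN, −78 °C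
Reagents that add atoms: none
Why: Oxazaborolidinone-catalysed vinylogous Mukaiyama aldol reaction, in which the chiral boron Lewis acid binds the enal and the dienol ether attacks through its γ-carbon on the open face to set C2 as S (the L-tryptophan catalyst would give the epimer), giving the E trisubstituted enal directly while isopropanol takes up the silyl group.

Step 10
Reactants: 15 methyl (2Z,4S,6Z,8S,10E)-2-(acetoxymethyl)-8-hydroxy-3-iodo-4-(methacryloyloxy)-6,10-dimethyl-12-oxododeca-2,6,10-trienoate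
Product: 16 methyl (2Z,4S,6Z,8S,10E)-8-acetoxy-2-(acetoxymethyl)-3-iodo-4-(methacryloyloxy)-6,10-dimethyl-12-oxododeca-2,6,10-trienoate
Conditions: Ac2O, pyridine, DMAP (cat.), CH2Cl2, 0 °C
Reagents that add atoms: acetic anhydride, CC(=O)OC(C)=O
Why: Acylation installs the C2 acetate of the target and removes the only hydroxyl that could compete in the later directed epoxidation, the weak base and low temperature avoiding vinylogous elimination.

Step 11
Reactants: 16 methyl (2Z,4S,6Z,8S,10E)-8-acetoxy-2-(acetoxymethyl)-3-iodo-4-(methacryloyloxy)-6,10-dimethyl-12-oxododeca-2,6,10-trienoate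
Product: 17 methyl (2Z,4S,6Z,8S,10E)-8-acetoxy-2-(acetoxymethyl)-12-hydroxy-3-iodo-4-(methacryloyloxy)-6,10-dimethyldodeca-2,6,10-trienoate
Conditions: NaBH4, CeCl3·7H2O, MeOH, −78 °C
Reagents that add atoms: none
Why: Luche reduction is 1,2-selective for the enal and at −78 °C leaves the acetates, the methacrylate and the hindered β-iodo enoate alone, giving the E allylic alcohol needed for directed epoxidation.

Step 12
Reactants: 17 methyl (2Z,4S,6Z,8S,10E)-8-acetoxy-2-(acetoxymethyl)-12-hydroxy-3-iodo-4-(methacryloyloxy)-6,10-dimethyldodeca-2,6,10-trienoate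
Product: 18 methyl (2Z,4S,6Z,8S)-8-acetoxy-2-(acetoxymethyl)-9-[(2R,3R)-3-(hydroxymethyl)-2-methyloxiran-2-yl]-3-iodo-4-(methacryloyloxy)-6-methylnona-2,6-dienoate
Conditions: Ti(OiPr)4, D-(−)-DIPT, TBHP, 4 Å MS, CH2Cl2, −20 °C
Reagents that add atoms: tert-butyl hydroperoxide, CC(C)(C)OO
Why: Sharpless asymmetric epoxidation, in which only the olefin bearing the free allylic hydroxyl reacts and the D-tartrate titanium complex delivers oxygen to the face that gives the (4R,5R) trans-epoxide under reagent control (as for geraniol-type alcohols), forming the oxirane ring.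

Step 13
Reactants: 18 methyl (2Z,4S,6Z,8S)-8-acetoxy-2-(acetoxymethyl)-9-[(2R,3R)-3-(hydroxymethyl)-2-methyloxiran-2-yl]-3-iodo-4-(methacryloyloxy)-6-methylnona-2,6-dienoate
Product: 19 methyl (2Z,4S,6Z,8S)-8-acetoxy-2-(acetoxymethyl)-9-[(2R,3S)-3-formyl-2-methyloxiran-2-yl]-3-iodo-4-(methacryloyloxy)-6-methylnona-2,6-dienoate
Conditions: DMP, pyridine, CH2Cl2, 0 °C to rt
Reagents that add atoms: none
Why: Dess–Martin oxidation converts the epoxy alcohol into the epoxy aldehyde without epimerisation or epoxide opening (the C5 descriptor becomes S only because the formyl group now outranks C4).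

Step 14
Reactants: 19 methyl (2Z,4S,6Z,8S)-8-acetoxy-2-(acetoxymethyl)-9-[(2R,3S)-3-formyl-2-methyloxiran-2-yl]-3-iodo-4-(methacryloyloxy)-6-methylnona-2,6-dienoate
Product: 20 (2S,4R,5R,6S,8S)-2,13-diacetoxy-4,5-epoxy-8-(methacryloyloxy)germacra-1(10)Z,7(11)-dien-12,6-olide (CNP0268364.3)
Conditions: CrCl2 (8 equiv), NiCl2 (5 mol %), DMSO–THF, 2 mM, rt
Reagents that add atoms: none
Why: Nozaki–Hiyama–Kishi reaction run as a macrocyclisation, in which zerovalent nickel inserts into the activated C7–I bond and transmetalation gives a trivalent vinylchromium that adds intramolecularly to the C6 aldehyde (the Z-1(10) olefin and the trans-epoxide pre-fold the chain, as in related chromium-mediated ten-ring closures onto 4,5-epoxy-6-als), the tether forcing attack anti to the C5–O bond with the chromium-bound carbonyl oxygen outside the nascent ring so that the 5,6-syn (6S) alkoxide forms and closes at once onto the cis methyl ester, so the ten-membered carbocycle and the butenolide arise in the same operation and the product is the target.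

**Compound list**

1 | (Z)-3-methylpent-2-en-4-yn-1-ol | C#C/C(C)=C\CO | starting material
2 | (Z)-tert-butyl[(3-methylpent-2-en-4-yn-1-yl)oxy]diphenylsilane | C#C/C(C)=C\CO[Si](c1ccccc1)(c1ccccc1)C(C)(C)C | intermediate
3 | dicyclohexyl[(1E,3Z)-5-[(tert-butyldiphenylsilyl)oxy]-3-methylpenta-1,3-dien-1-yl]borane | C1CCCCC1B(C1CCCCC1)/C=C/C(C)=C\CO[Si](c1ccccc1)(c1ccccc1)C(C)(C)C | intermediate
4 | (Z)-5-[(tert-butyldiphenylsilyl)oxy]-3-methylpent-3-enal | O=CC/C(C)=C\CO[Si](c1ccccc1)(c1ccccc1)C(C)(C)C | intermediate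
5 | methyl propiolate | C#CC(=O)OC | starting material
6 | methyl (4S,6Z)-8-[(tert-butyldiphenylsilyl)oxy]-4-hydroxy-6-methyloct-6-en-2-ynoate | O[C@H](C#CC(=O)OC)C/C(C)=C\CO[Si](c1ccccc1)(c1ccccc1)C(C)(C)C | intermediate
7 | methyl (4S,6Z)-8-[(tert-butyldiphenylsilyl)oxy]-4-(methacryloyloxy)-6-methyloct-6-en-2-ynoate | C=C(C)C(=O)O[C@H](C#CC(=O)OC)C/C(C)=C\CO[Si](c1ccccc1)(c1ccccc1)C(C)(C)C | intermediate
8 | formaldehyde (from paraformaldehyde) | C=O | starting material
9 | methyl (2Z,4S,6Z)-8-[(tert-butyldiphenylsilyl)oxy]-2-(hydroxymethyl)-3-iodo-4-(methacryloyloxy)-6-methylocta-2,6-dienoate | C=C(C)C(=O)O[C@H](/C(I)=C(\CO)C(=O)OC)C/C(C)=C\CO[Si](c1ccccc1)(c1ccccc1)C(C)(C)C | intermediate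
10 | methyl (2Z,4S,6Z)-2-(acetoxymethyl)-8-[(tert-butyldiphenylsilyl)oxy]-3-iodo-4-(methacryloyloxy)-6-methylocta-2,6-dienoate | C=C(C)C(=O)O[C@H](/C(I)=C(\COC(C)=O)C(=O)OC)C/C(C)=C\CO[Si](c1ccccc1)(c1ccccc1)C(C)(C)C | intermediate
11 | methyl (2Z,4S,6Z)-2-(acetoxymethyl)-8-hydroxy-3-iodo-4-(methacryloyloxy)-6-methylocta-2,6-dienoate | C=C(C)C(=O)O[C@H](/C(I)=C(\COC(C)=O)C(=O)OC)C/C(C)=C\CO | intermediate
12 | methyl (2Z,4S,6Z)-2-(acetoxymethyl)-3-iodo-4-(methacryloyloxy)-6-methyl-8-oxoocta-2,6-dienoate | C=C(C)C(=O)O[C@H](/C(I)=C(\COC(C)=O)C(=O)OC)C/C(C)=C\C=O | intermediate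
13 | 3-methylbut-2-enal (prenal) | CC(C)=CC=O | starting material
14 | (E)-tert-butyldimethyl[(3-methylbuta-1,3-dien-1-yl)oxy]silane | C=C(C)/C=C/O[Si](C)(C)C(C)(C)C | intermediate
15 | methyl (2Z,4S,6Z,8S,10E)-2-(acetoxymethyl)-8-hydroxy-3-iodo-4-(methacryloyloxy)-6,10-dimethyl-12-oxododeca-2,6,10-trienoate | C=C(C)C(=O)O[C@H](/C(I)=C(\COC(C)=O)C(=O)OC)C/C(C)=C\[C@@H](O)C/C(C)=C/C=O | intermediate
16 | methyl (2Z,4S,6Z,8S,10E)-8-acetoxy-2-(acetoxymethyl)-3-iodo-4-(methacryloyloxy)-6,10-dimethyl-12-oxododeca-2,6,10-trienoate | C=C(C)C(=O)O[C@H](/C(I)=C(\COC(C)=O)C(=O)OC)C/C(C)=C\[C@@H](OC(C)=O)C/C(C)=C/C=O | intermediate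
17 | methyl (2Z,4S,6Z,8S,10E)-8-acetoxy-2-(acetoxymethyl)-12-hydroxy-3-iodo-4-(methacryloyloxy)-6,10-dimethyldodeca-2,6,10-trienoate | C=C(C)C(=O)O[C@H](/C(I)=C(\COC(C)=O)C(=O)OC)C/C(C)=C\[C@@H](OC(C)=O)C/C(C)=C/CO | intermediate
18 | methyl (2Z,4S,6Z,8S)-8-acetoxy-2-(acetoxymethyl)-9-[(2R,3R)-3-(hydroxymethyl)-2-methyloxiran-2-yl]-3-iodo-4-(methacryloyloxy)-6-methylnona-2,6-dienoate | C=C(C)C(=O)O[C@H](/C(I)=C(\COC(C)=O)C(=O)OC)C/C(C)=C\[C@@H](OC(C)=O)C[C@@]1(C)O[C@@H]1CO | intermediate
19 | methyl (2Z,4S,6Z,8S)-8-acetoxy-2-(acetoxymethyl)-9-[(2R,3S)-3-formyl-2-methyloxiran-2-yl]-3-iodo-4-(methacryloyloxy)-6-methylnona-2,6-dienoate | C=C(C)C(=O)O[C@H](/C(I)=C(\COC(C)=O)C(=O)OC)C/C(C)=C\[C@@H](OC(C)=O)C[C@@]1(C)O[C@@H]1C=O | intermediate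
20 | (2S,4R,5R,6S,8S)-2,13-diacetoxy-4,5-epoxy-8-(methacryloyloxy)germacra-1(10)Z,7(11)-dien-12,6-olide (CNP0268364.3) | C=C(C)C(=O)O[C@H]1C/C(C)=C\[C@@H](OC(C)=O)C[C@@]2(C)O[C@@H]2[C@H]2OC(=O)C(COC(C)=O)=C12 | target

**Step count and risks**

Total step count: 14. Longest linear sequence: 13 steps (steps 1–7 and 9–14; step 8 is a one-step side branch).

The three steps most likely to fail are 14, 5 and 3.

Step 14 (ring closure) is the most exposed. The ten-membered closure competes with simple reduction of the iodide, the acyloxy group next to the vinyl metal could be lost by β-elimination, and C6 could form as the epimer (open-chain additions to this epoxy aldehyde favour the 5,6-anti product, so the route relies on the ring constraint). The fallback sets out from 16. The same Ni/Cr conditions (CrCl2, NiCl2, DMSO–THF, high dilution, optionally with a chiral sulfonamide ligand on chromium to steer C6) close the vinyl iodide onto the more robust enal and give, again with lactonisation in the same operation, the epoxide-free macrocycle (2S,6R,8S)-2,13-diacetoxy-8-(methacryloyloxy)germacra-1(10)Z,4E,7(11)-trien-12,6-olide F1, which has the same spatial arrangement at C6 as the target. The strained E-4,5 olefin of this lactone is then epoxidised from its outer face (mCPBA, NaHCO3, CH2Cl2, −20 °C, or a Shi ketone with Oxone for reagent control). This comes back to the route at 20 and makes steps 11–13 unnecessary.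

Step 5 (iodo-aldol) may be sluggish with a 3-substituted ynoate and formaldehyde, or may give the wrong olefin geometry. The fallback sets out from 6 and delivers C13 from the C8 oxygen, so that a ring fixes the geometry:
- Chloromethyl chloroformate and pyridine give the chloromethyl carbonate F2.
- NaI and MgI2 in MeCN effect Finkelstein exchange, conjugate addition of iodide to C7 and intramolecular C-alkylation of the allenolate by the tethered O–CH2–I. This closes the seven-membered cyclic carbonate F3, in which C13 must be cis to C8 and iodine cis to the ester.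
- Brief K2CO3 in MeOH at 0 °C gives the diol F4.
- AcCl with 2,4,6-collidine at −78 °C acetylates only the primary hydroxyl to give the monoacetate F5.
- Methacrylic anhydride with DMAP then comes back to the route at 10.

Step 3 (alkynylation) may suffer from enolisation or isomerisation of the β,γ-unsaturated aldehyde under the zinc conditions, or from modest selectivity. The fallback sets out from 4 and moves the stereo-defining event from the addition to a reduction. Lithium methyl propiolate (LiHMDS, THF, −78 °C) adds without selectivity to give the racemic propargylic alcohol F6. MnO2 gives the ynone F7. Midland reduction with (S)-Alpine-Borane then sets 8S and comes back to the route at 6.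

Further compounds
F1 | step 14 | (2S,6R,8S)-2,13-diacetoxy-8-(methacryloyloxy)germacra-1(10)Z,4E,7(11)-trien-12,6-olide | C=C(C)C(=O)O[C@H]1C/C(C)=C\[C@@H](OC(C)=O)C/C(C)=C/[C@H]2OC(=O)C(COC(C)=O)=C12
F2 | step 5 | methyl (4S,6Z)-8-[(tert-butyldiphenylsilyl)oxy]-4-{[(chloromethoxy)carbonyl]oxy}-6-methyloct-6-en-2-ynoate | ClCOC(=O)O[C@H](C#CC(=O)OC)C/C(C)=C\CO[Si](c1ccccc1)(c1ccccc1)C(C)(C)C
F3 | step 5 | methyl (S)-4-{(Z)-4-[(tert-butyldiphenylsilyl)oxy]-2-methylbut-2-en-1-yl}-5-iodo-2-oxo-4,7-dihydro-1,3-dioxepine-6-carboxylate | COC(=O)C1=C(I)[C@H](C/C(C)=C\CO[Si](c2ccccc2)(c2ccccc2)C(C)(C)C)OC(=O)OC1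
F4 | step 5 | methyl (2Z,4S,6Z)-8-[(tert-butyldiphenylsilyl)oxy]-4-hydroxy-2-(hydroxymethyl)-3-iodo-6-methylocta-2,6-dienoate | O[C@H](/C(I)=C(\CO)C(=O)OC)C/C(C)=C\CO[Si](c1ccccc1)(c1ccccc1)C(C)(C)C
F5 | step 5 | methyl (2Z,4S,6Z)-2-(acetoxymethyl)-8-[(tert-butyldiphenylsilyl)oxy]-4-hydroxy-3-iodo-6-methylocta-2,6-dienoate | O[C@H](/C(I)=C(\COC(C)=O)C(=O)OC)C/C(C)=C\CO[Si](c1ccccc1)(c1ccccc1)C(C)(C)C
F6 | step 3 | methyl (6Z)-8-[(tert-butyldiphenylsilyl)oxy]-4-hydroxy-6-methyloct-6-en-2-ynoate (racemic at C4) | OC(C#CC(=O)OC)C/C(C)=C\CO[Si](c1ccccc1)(c1ccccc1)C(C)(C)C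
F7 | step 3 | methyl (6Z)-8-[(tert-butyldiphenylsilyl)oxy]-6-methyl-4-oxooct-6-en-2-ynoate | O=C(C#CC(=O)OC)C/C(C)=C\CO[Si](c1ccccc1)(c1ccccc1)C(C)(C)C
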